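**Strategy**

The target is the all-catechin (4α→8) tetramer. Its three interflavan bonds are made last, by adding one benzyl-protected flavan-3,4-diol electrophile three times to tetra-O-benzylcatechin, so the three upper units share one precursor. Everything rests on building ring C of that diol by closing the aryl ether bond O1–C8a: a palladium-catalysed etherification of an open-chain (S,Z)-allylic alcohol whose ring A carries bromine on C8a. The step exploits that O1 sits on stereogenic C2 and C8a on ring A, so C2, set by asymmetric alkynylation, is never touched; the Z C3=C4 alkene that holds O1 near C8a is then dihydroxylated to give 3-OH and the C4 leaving group.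

Key step: step 5

Assumption: the target is catechin-(4α→8)-catechin-(4α→8)-catechin-(4α→8)-catechin (every unit 2R,3S, 2,3-trans, 3,4-trans); units are numbered 1 to 4 from the end with free C8 to the end with the C4 methylene, flavan numbering is used for open-chain precursors too, and compounds 1, 5 and 11 are taken as purchasable.

**Route**

Step 1
Reactants: 1 1,3-bis(benzyloxy)-5-bromobenzene
Product: 3 2,4-bis(benzyloxy)-6-bromobenzaldehyde, via aryl iminium salt 2 (not isolated)
Conditions: POCl3, DMF, 0 °C to 60 °C; then aq. NaOAc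
Reagents that add atoms: N,N-dimethylformamide CN(C)C=O; water O
Why: Vilsmeier–Haack formylation, in which the chloroiminium ion should attack the ring carbon that is para to one benzyloxy group and flanked by the other benzyloxy group and bromine, because attack para to an alkoxy group is electronically preferred over attack between the two alkoxy groups, so that bromine ends up ortho to the new carbon, on the later C8a.

Step 2
Reactants: 3 2,4-bis(benzyloxy)-6-bromobenzaldehyde
Product: 4 1,5-bis(benzyloxy)-3-bromo-2-ethynylbenzene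
Conditions: dimethyl (1-diazo-2-oxopropyl)phosphonate, K2CO3, MeOH/THF, 0 °C to rt
Reagents that add atoms: dimethyl (1-diazo-2-oxopropyl)phosphonate CC(=O)C(=[N+]=[N-])P(=O)(OC)OC
Why: Ohira–Bestmann variant of the Seyferth–Gilbert homologation, in which the diazomethylphosphonate anion formed by methanolysis adds to the aldehyde and loss of phosphate and N2 with 1,2-hydrogen shift gives the terminal alkyne under conditions that spare the aryl bromide and the benzyl ethers.

Step 3
Reactants: 4 1,5-bis(benzyloxy)-3-bromo-2-ethynylbenzene; 5 3,4-bis(benzyloxy)benzaldehyde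
Product: 7 (R)-1-[3,4-bis(benzyloxy)phenyl]-3-[2,4-bis(benzyloxy)-6-bromophenyl]prop-2-yn-1-ol, via alkynyl(ethyl)zinc 6 (not isolated)
Conditions: Et2Zn, toluene, reflux; then (S)-BINOL (20 mol%), Ti(OiPr)4 (50 mol%), CH2Cl2, rt, then 5; aq. NH4Cl
Reagents that add atoms: none
Why: Catalytic enantioselective alkynylzinc addition to an aromatic aldehyde, in which the titanium BINOLate activates 5 and is expected to expose its Si face to zinc acetylide 6, setting the carbinol carbon (the later C2) as R (the BINOL antipode would be taken should the facial sense prove opposite).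

Step 4
Reactants: 7 (R)-1-[3,4-bis(benzyloxy)phenyl]-3-[2,4-bis(benzyloxy)-6-bromophenyl]prop-2-yn-1-ol
Product: 8 (S,Z)-1-[3,4-bis(benzyloxy)phenyl]-3-[2,4-bis(benzyloxy)-6-bromophenyl]prop-2-en-1-ol
Conditions: H2 (1 atm), Pd/CaCO3 poisoned with Pb(OAc)2, quinoline, EtOAc, rt
Reagents that add atoms: none
Why: Lindlar semi-hydrogenation, whose syn delivery of H2 on the poisoned palladium surface should give the Z alkene without touching the C–Br bond, the benzyl ethers or the carbinol centre (the descriptor changes from R to S only because the alkenyl carbon ranks below the aryl group).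

Step 5
Reactants: 8 (S,Z)-1-[3,4-bis(benzyloxy)phenyl]-3-[2,4-bis(benzyloxy)-6-bromophenyl]prop-2-en-1-ol
Product: 9 (S)-5,7-bis(benzyloxy)-2-[3,4-bis(benzyloxy)phenyl]-2H-chromene
Conditions: Pd(OAc)2 (5 mol%), 2-(di-tert-butylphosphino)-1,1'-binaphthyl (6 mol%), Cs2CO3, toluene, 65 °C, dark
Reagents that add atoms: none
Why: Zerovalent palladium (from Pd(OAc)2 and the phosphine) inserts into the C8a–Br bond of ring A, Cs2CO3 turns the C2 hydroxyl into an alkoxide bound to the divalent palladium centre, and C–O reductive elimination from this seven-membered palladacycle forms O1–C8a. The closest known reaction is the intramolecular Buchwald–Hartwig etherification of aryl bromides with secondary alcohols. Ring C (the six-membered 2H-pyran ring) is closed by formal 6-exo attack of the C2 oxygen on C8a, the Z C3=C4 bond holding the two ends within reach. No stereocentre is formed, and C2 keeps its configuration (S in both 8 and 9) because its C–O bond is never broken. The step needs C–O reductive elimination to outrun β-hydride elimination of the palladium alkoxide, which the bulky electron-rich di-tert-butylphosphine is chosen to secure, and it needs a single site of closure, which is secured because C8a carries the only halogen and lies ortho to the side chain. Mild heating in the dark is meant to keep the 2H-chromene from electrocyclic ring opening, which would erode C2.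

Step 6
Reactants: 9 (S)-5,7-bis(benzyloxy)-2-[3,4-bis(benzyloxy)phenyl]-2H-chromene
Product: 10 (2R,3S,4S)-5,7-bis(benzyloxy)-2-[3,4-bis(benzyloxy)phenyl]chromane-3,4-diol
Conditions: OsO4 (2 mol%), N-methylmorpholine N-oxide, acetone/H2O, 0 °C
Reagents that add atoms: N-methylmorpholine N-oxide C[N+]1([O-])CCOCC1; water O
Why: Upjohn dihydroxylation, in which OsO4 should add suprafacially to the electron-rich C3=C4 bond from the face opposite to the C2 aryl group, so that the new 3-OH is trans to that aryl group (3S) and the 4-OH is cis to the 3-OH (4S).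

Step 7
Reactants: 11 (+)-catechin, (2R,3S)
Product: 12 5,7,3',4'-tetra-O-benzyl-(+)-catechin
Conditions: BnBr, K2CO3, DMF, 0 °C to rt, argon
Reagents that add atoms: benzyl bromide BrCc1ccccc1
Why: Williamson ether synthesis in which K2CO3 deprotonates only the four phenols, so the secondary 3-OH stays free and C2 and C3 are untouched.

Step 8
Reactants: 10 (2R,3S,4S)-5,7-bis(benzyloxy)-2-[3,4-bis(benzyloxy)phenyl]chromane-3,4-diol; 12 5,7,3',4'-tetra-O-benzyl-(+)-catechin (4 equiv)
Product: 13 octa-O-benzyl catechin-(4α→8)-catechin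
Conditions: TMSOTf (0.1 equiv), CH2Cl2, 4 Å molecular sieves, −78 to −40 °C; Et3N quench
Reagents that add atoms: none
Why: Acid-catalysed Friedel–Crafts-type condensation of a flavan-3,4-diol and a flavan-3-ol with loss of water, in which ionisation of the C4–OH of 10 gives a benzylic cation stabilised by O1 and the 5,7-dialkoxy ring that should be attacked by C8 of 12 (less hindered than C6, which lies between two benzyloxy groups) on the face anti to the 3-OH, setting the new C4 as 4α (3,4-trans), while the excess of 12 suppresses self-condensation of 10.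

Step 9
Reactants: 10 (2R,3S,4S)-5,7-bis(benzyloxy)-2-[3,4-bis(benzyloxy)phenyl]chromane-3,4-diol; 13 octa-O-benzyl catechin-(4α→8)-catechin (3 equiv)
Product: 14 dodeca-O-benzyl catechin-(4α→8)-catechin-(4α→8)-catechin
Conditions: TMSOTf (0.1 equiv), CH2Cl2, 4 Å molecular sieves, −78 to −40 °C; Et3N quench
Reagents that add atoms: none
Why: The same Friedel–Crafts-type condensation with loss of water, in which the cation from 10 should be taken up by the only free C8 of 13 (that of its upper unit, more accessible than any C6) anti to the 3-OH, again giving the 4α (3,4-trans) bond.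

Step 10
Reactants: 10 (2R,3S,4S)-5,7-bis(benzyloxy)-2-[3,4-bis(benzyloxy)phenyl]chromane-3,4-diol; 14 dodeca-O-benzyl catechin-(4α→8)-catechin-(4α→8)-catechin (2 equiv)
Product: 15 hexadeca-O-benzyl catechin-(4α→8)-catechin-(4α→8)-catechin-(4α→8)-catechin
Conditions: TMSOTf (0.1 equiv), CH2Cl2, 4 Å molecular sieves, −78 to −40 °C; Et3N quench
Reagents that add atoms: none
Why: Third Friedel–Crafts-type condensation with loss of water, in which the cation from 10 should attack the free C8 of the upper unit of 14 anti to its own 3-OH, setting the last C4 as 4α (3,4-trans).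

Step 11
Reactants: 15 hexadeca-O-benzyl catechin-(4α→8)-catechin-(4α→8)-catechin-(4α→8)-catechin
Product: 16 catechin-(4α→8)-catechin-(4α→8)-catechin-(4α→8)-catechin
Conditions: H2 (1 atm), Pd(OH)2/C, THF/MeOH/H2O, rt
Reagents that add atoms: none
Why: Hydrogenolysis of the sixteen benzyl ethers under neutral conditions, which should leave the acid-labile interflavan bonds and all twelve stereocentres intact.

**Compound list**

1 | 1,3-bis(benzyloxy)-5-bromobenzene | Brc1cc(OCc2ccccc2)cc(OCc2ccccc2)c1 | starting material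
2 | N-[2,4-bis(benzyloxy)-6-bromobenzylidene]-N-methylmethanaminium dichlorophosphate (aryl iminium salt) | C[N+](C)=Cc1c(Br)cc(OCc2ccccc2)cc1OCc1ccccc1.[O-]P(Cl)(Cl)=O | intermediate
3 | 2,4-bis(benzyloxy)-6-bromobenzaldehyde | O=Cc1c(Br)cc(OCc2ccccc2)cc1OCc1ccccc1 | intermediate
4 | 1,5-bis(benzyloxy)-3-bromo-2-ethynylbenzene | C#Cc1c(Br)cc(OCc2ccccc2)cc1OCc1ccccc1 | intermediate
5 | 3,4-bis(benzyloxy)benzaldehyde | O=Cc1ccc(OCc2ccccc2)c(OCc2ccccc2)c1 | starting material
6 | {[2,4-bis(benzyloxy)-6-bromophenyl]ethynyl}(ethyl)zinc | CC[Zn]C#Cc1c(Br)cc(OCc2ccccc2)cc1OCc1ccccc1 | intermediate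
7 | (R)-1-[3,4-bis(benzyloxy)phenyl]-3-[2,4-bis(benzyloxy)-6-bromophenyl]prop-2-yn-1-ol | O[C@H](c1ccc(OCc3ccccc3)c(OCc3ccccc3)c1)C#Cc1c(Br)cc(OCc3ccccc3)cc1OCc1ccccc1 | intermediate
8 | (S,Z)-1-[3,4-bis(benzyloxy)phenyl]-3-[2,4-bis(benzyloxy)-6-bromophenyl]prop-2-en-1-ol | O[C@H](c1ccc(OCc3ccccc3)c(OCc3ccccc3)c1)/C=C\c1c(Br)cc(OCc3ccccc3)cc1OCc1ccccc1 | intermediate
9 | (S)-5,7-bis(benzyloxy)-2-[3,4-bis(benzyloxy)phenyl]-2H-chromene | C(c3ccccc3)Oc1cc(OCc3ccccc3)c2c(c1)O[C@H](c1ccc(OCc3ccccc3)c(OCc3ccccc3)c1)C=C2 | intermediate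
10 | (2R,3S,4S)-5,7-bis(benzyloxy)-2-[3,4-bis(benzyloxy)phenyl]chromane-3,4-diol (2,3-trans, 3,4-cis) | C(c3ccccc3)Oc1cc(OCc3ccccc3)c2c(c1)O[C@H](c1ccc(OCc3ccccc3)c(OCc3ccccc3)c1)[C@@H](O)[C@H]2O | intermediate
11 | (+)-catechin, (2R,3S) | Oc1cc(O)c2c(c1)O[C@H](c1ccc(O)c(O)c1)[C@@H](O)C2 | starting material
12 | 5,7,3',4'-tetra-O-benzyl-(+)-catechin | C(c3ccccc3)Oc1cc(OCc3ccccc3)c2c(c1)O[C@H](c1ccc(OCc3ccccc3)c(OCc3ccccc3)c1)[C@@H](O)C2 | intermediate
13 | octa-O-benzyl catechin-(4α→8)-catechin | C(c3ccccc3)Oc1cc(OCc3ccccc3)c2c(c1)O[C@H](c1ccc(OCc3ccccc3)c(OCc3ccccc3)c1)[C@@H](O)[C@@H]2c1c(OCc3ccccc3)cc(OCc3ccccc3)c2c1O[C@H](c1ccc(OCc3ccccc3)c(OCc3ccccc3)c1)[C@@H](O)C2 | intermediate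
14 | dodeca-O-benzyl catechin-(4α→8)-catechin-(4α→8)-catechin | C(c3ccccc3)Oc1cc(OCc3ccccc3)c2c(c1)O[C@H](c1ccc(OCc3ccccc3)c(OCc3ccccc3)c1)[C@@H](O)[C@@H]2c1c(OCc3ccccc3)cc(OCc3ccccc3)c2c1O[C@H](c1ccc(OCc3ccccc3)c(OCc3ccccc3)c1)[C@@H](O)[C@@H]2c1c(OCc3ccccc3)cc(OCc3ccccc3)c2c1O[C@H](c1ccc(OCc3ccccc3)c(OCc3ccccc3)c1)[C@@H](O)C2 | intermediate
15 | hexadeca-O-benzyl catechin-(4α→8)-catechin-(4α→8)-catechin-(4α→8)-catechin | C(c3ccccc3)Oc1cc(OCc3ccccc3)c2c(c1)O[C@H](c1ccc(OCc3ccccc3)c(OCc3ccccc3)c1)[C@@H](O)[C@@H]2c1c(OCc3ccccc3)cc(OCc3ccccc3)c2c1O[C@H](c1ccc(OCc3ccccc3)c(OCc3ccccc3)c1)[C@@H](O)[C@@H]2c1c(OCc3ccccc3)cc(OCc3ccccc3)c2c1O[C@H](c1ccc(OCc3ccccc3)c(OCc3ccccc3)c1)[C@@H](O)[C@@H]2c1c(OCc3ccccc3)cc(OCc3ccccc3)c2c1O[C@H](c1ccc(OCc3ccccc3)c(OCc3ccccc3)c1)[C@@H](O)C2 | intermediate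
16 | catechin-(4α→8)-catechin-(4α→8)-catechin-(4α→8)-catechin (CNP0236700.2) | Oc1cc(O)c2c(c1)O[C@H](c1ccc(O)c(O)c1)[C@@H](O)[C@@H]2c1c(O)cc(O)c2c1O[C@H](c1ccc(O)c(O)c1)[C@@H](O)[C@@H]2c1c(O)cc(O)c2c1O[C@H](c1ccc(O)c(O)c1)[C@@H](O)[C@@H]2c1c(O)cc(O)c2c1O[C@H](c1ccc(O)c(O)c1)[C@@H](O)C2 | target

**Count and risks**

Total steps: 11. Longest linear sequence: 10 (steps 1 to 6, then 8 to 11; step 7 is a one-step branch).

Most likely to fail, first: step 5. The palladium alkoxide may undergo β-hydride elimination (enone plus debrominated arene), the doubly activated allylic alcohol may isomerise under base, or C2 may erode through reversible ring opening of the chromene. The fallback sets out from 8 and moves the ring closure onto a saturated substrate. Silylation (TBSCl, imidazole, DMF) should give the tert-butyldimethylsilyl ether F1. OsO4/N-methylmorpholine N-oxide should then add syn across the Z alkene and anti to the allylic silyloxy group, giving the silyloxy diol F2 with the erythro C2/C3 pattern that a 2,3-trans ring needs. 2,2-Dimethoxypropane/PPTS should give the acetonide F3, and TBAF the free benzylic alcohol F4. The same Pd(OAc)2/phosphine/Cs2CO3 etherification, now on a saturated secondary benzylic alcohol, should close O1–C8a to the 3,4-O-isopropylidene chromane F5. F5 then takes the place of 10 in steps 8 to 10 (TMSOTf opens the acetal at the benzylic C4–O bond and acetone is lost), so the route is rejoined at 13.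

Second: step 10. Self-condensation of the diol electrophile may compete with attack by the hindered trimer and give oligomer mixtures, and regiocontrol may be lost. The fallback sets out from 10. NBS (1 equiv, CH2Cl2, −78 °C) should brominate C8 to give the 8-bromo diol F6, which can no longer act as a nucleophile. Near-equimolar coupling of F6 with 14 under the same acid catalysis should give the 8-bromo hexadeca-O-benzyl tetramer F7. Hydrogenolysis as in step 11 with added Et3N should remove the bromine together with the benzyl groups, rejoining the route at 16.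

Third: step 3. The zinc acetylide is flanked by bromine and a benzyloxy group, so addition may be slow or poorly face-selective. The fallback sets out from 4 and 5. Deprotonation of 4 with LiN(SiMe3)2 (THF, −78 °C), which spares the aryl bromide, and addition of the lithium acetylide to 5 should give the racemic propargylic alcohol F8. MnO2 oxidation should give the ynone F9. Asymmetric transfer hydrogenation (RuCl(p-cymene)(TsDPEN), enantiomer chosen to deliver the R carbinol, 2-propanol, rt) rejoins the route at 7.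

**Further compounds**

F1 | step 5 | tert-butyldimethylsilyl ether of 8 | CC(C)(C)[Si](C)(C)O[C@H](c1ccc(OCc3ccccc3)c(OCc3ccccc3)c1)/C=C\c1c(Br)cc(OCc3ccccc3)cc1OCc1ccccc1
F2 | step 5 | (1R,2S,3S)-1-[3,4-bis(benzyloxy)phenyl]-3-[2,4-bis(benzyloxy)-6-bromophenyl]-1-(tert-butyldimethylsilyloxy)propane-2,3-diol | CC(C)(C)[Si](C)(C)O[C@H](c1ccc(OCc3ccccc3)c(OCc3ccccc3)c1)[C@@H](O)[C@@H](O)c1c(Br)cc(OCc3ccccc3)cc1OCc1ccccc1
F3 | step 5 | 2,3-O-isopropylidene acetal of F2 | CC(C)(C)[Si](C)(C)O[C@H](c1ccc(OCc3ccccc3)c(OCc3ccccc3)c1)[C@H]4OC(C)(C)O[C@H]4c1c(Br)cc(OCc3ccccc3)cc1OCc1ccccc1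
F4 | step 5 | desilylated acetonide alcohol (free hydroxyl on the carbon bearing the 3,4-bis(benzyloxy)phenyl group) | O[C@H](c1ccc(OCc3ccccc3)c(OCc3ccccc3)c1)[C@H]4OC(C)(C)O[C@H]4c1c(Br)cc(OCc3ccccc3)cc1OCc1ccccc1
F5 | step 5 | 3,4-O-isopropylidene acetal of 10 | C(c3ccccc3)Oc1cc(OCc3ccccc3)c2c(c1)O[C@H](c1ccc(OCc3ccccc3)c(OCc3ccccc3)c1)[C@H]4OC(C)(C)O[C@@H]24
F6 | step 10 | 8-bromo derivative of 10 | C(c3ccccc3)Oc1cc(OCc3ccccc3)c2c(c1Br)O[C@H](c1ccc(OCc3ccccc3)c(OCc3ccccc3)c1)[C@@H](O)[C@H]2O
F7 | step 10 | 8-bromo derivative of 15 (bromine on C8 of unit 1) | C(c3ccccc3)Oc1cc(OCc3ccccc3)c2c(c1Br)O[C@H](c1ccc(OCc3ccccc3)c(OCc3ccccc3)c1)[C@@H](O)[C@@H]2c1c(OCc3ccccc3)cc(OCc3ccccc3)c2c1O[C@H](c1ccc(OCc3ccccc3)c(OCc3ccccc3)c1)[C@@H](O)[C@@H]2c1c(OCc3ccccc3)cc(OCc3ccccc3)c2c1O[C@H](c1ccc(OCc3ccccc3)c(OCc3ccccc3)c1)[C@@H](O)[C@@H]2c1c(OCc3ccccc3)cc(OCc3ccccc3)c2c1O[C@H](c1ccc(OCc3ccccc3)c(OCc3ccccc3)c1)[C@@H](O)C2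
F8 | step 3 | racemic 1-[3,4-bis(benzyloxy)phenyl]-3-[2,4-bis(benzyloxy)-6-bromophenyl]prop-2-yn-1-ol | OC(c1ccc(OCc3ccccc3)c(OCc3ccccc3)c1)C#Cc1c(Br)cc(OCc3ccccc3)cc1OCc1ccccc1
F9 | step 3 | 1-[3,4-bis(benzyloxy)phenyl]-3-[2,4-bis(benzyloxy)-6-bromophenyl]prop-2-yn-1-one | O=C(c1ccc(OCc3ccccc3)c(OCc3ccccc3)c1)C#Cc1c(Br)cc(OCc3ccccc3)cc1OCc1ccccc1
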